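The dihydropyran ring is disconnected at C4–C4a and O1–C8a, so that a γ-bromo tertiary alcohol carrying the finished C2 stereocentre (from (R)-citramalic acid) is annulated onto a fully substituted aryl iodide. The key step, a palladium/norbornene (Catellani-type) ortho C–H alkylation with ipso C–O closure, exploits that C4a of the benzene ring is a free C–H beside the iodine-bearing C8a, while the other neighbour, C8, is blocked by the prenyl group. Its precursors are an iodo-prenyl-cresol MOM ether and a bromo hydroxy ester; the ester later becomes the (E)-dienyl chain, and the C6 carboxyl is added last by ortho-carboxylation of the C5 phenol.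

Key step: step 9

Assumption: the target is (R) at C2 (priority O1 > dienyl > C3 > CH3), taken unchanged from (R)-citramalic acid; diethyl (3-methylbut-2-en-1-yl)phosphonate and MeOMgOCO2Me in DMF are taken as purchasable reagents.

**Aryl iodide (steps 1–5)**

Step 1
Reactants: 1 2-iodo-6-methylbenzoic acid
Product: 2 (2-iodo-6-methylphenyl)methanol
Conditions: BH3·THF, THF, 0 °C to reflux; MeOH, then aqueous work-up
Reagents that add atoms: none
Why: Borane reduction of a carboxylic acid should take the hindered acid chemoselectively to the benzylic alcohol without touching the aryl iodide.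

Step 2
Reactants: 2 (2-iodo-6-methylphenyl)methanol
Product: 3 2-(bromomethyl)-1-iodo-3-methylbenzene
Conditions: PBr3, Et2O, 0 °C
Reagents that add atoms: phosphorus tribromide, BrP(Br)Br
Why: Bromination of a primary benzylic alcohol with PBr3 proceeds by SN2 displacement of the phosphite ester and leaves the aryl iodide alone.

Step 3
Reactants: 3 2-(bromomethyl)-1-iodo-3-methylbenzene; 4 (2-methylprop-1-en-1-yl)magnesium bromide
Product: 5 1-iodo-3-methyl-2-(3-methylbut-2-en-1-yl)benzene
Conditions: copper iodide CuI (10 mol%), THF, −40 to 0 °C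
Reagents that add atoms: none
Why: Copper-catalysed Kochi-type C(sp3)–C(sp2) coupling of the benzylic bromide with the alkenyl Grignard reagent should build the prenyl group at a temperature at which the aryl iodide does not undergo exchange.

Step 4
Reactants: 5 1-iodo-3-methyl-2-(3-methylbut-2-en-1-yl)benzene
Product: 7 3-iodo-5-methyl-4-(3-methylbut-2-en-1-yl)phenol, via aryl pinacol boronate 6 (not isolated)
Conditions: [Ir(OMe)(cod)]2 (1.5 mol%), 4,4'-di-tert-butyl-2,2'-bipyridine (3 mol%), B2pin2, THF, 70 °C; then NaOH, H2O2 (30% aq.), THF, 0 °C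
Reagents that add atoms: bis(pinacolato)diboron, CC1(C)OB(OC1(C)C)B1OC(C)(C)C(C)(C)O1; hydrogen peroxide, OO
Why: Iridium-catalysed C–H borylation (Hartwig–Miyaura–Smith) is sterically controlled and should borylate the only C–H without an ortho substituent (meta to both iodine and methyl), and the boronate is oxidised in the same flask to the phenol under conditions that spare the aryl iodide and the trisubstituted alkene.

Step 5
Reactants: 7 3-iodo-5-methyl-4-(3-methylbut-2-en-1-yl)phenol
Product: 8 1-iodo-5-(methoxymethoxy)-3-methyl-2-(3-methylbut-2-en-1-yl)benzene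
Conditions: MOMCl, i-Pr2NEt, CH2Cl2, 0 °C to rt
Reagents that add atoms: chloromethyl methyl ether, COCCl
Why: Williamson-type O-alkylation with MOMCl gives a small, base-stable acetal that should prevent O-alkylation of the phenol by the alkyl bromide in the key step.

**Bromo hydroxy ester (steps 6–8)**

Step 6
Reactants: 9 (R)-citramalic acid [(2R)-2-hydroxy-2-methylbutanedioic acid]
Product: 10 2-[(4R)-2,2,4-trimethyl-5-oxo-1,3-dioxolan-4-yl]acetic acid
Conditions: 2,2-dimethoxypropane, TsOH (cat.), rt
Reagents that add atoms: 2,2-dimethoxypropane, COC(C)(C)OC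
Why: Acid-catalysed acetonide formation (transacetalisation) closes the five-membered 1,3-dioxolan-4-one on the α-hydroxy acid unit and leaves the β-carboxyl free, with the stereocentre untouched.

Step 7
Reactants: 10 2-[(4R)-2,2,4-trimethyl-5-oxo-1,3-dioxolan-4-yl]acetic acid
Product: 12 (3R)-3-hydroxy-3-methyldihydrofuran-2(3H)-one, via hydroxyethyl dioxolanone 11 (not isolated)
Conditions: BH3·THF, THF, 0 °C to rt; MeOH; then TsOH (cat.), CH2Cl2, rt
Reagents that add atoms: none
Why: Borane reduction takes the free carboxylic acid to the primary alcohol in the presence of the dioxolanone, and acid then triggers lactonisation by intramolecular transacylation with loss of acetone; the stereocentre is not involved.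

Step 8
Reactants: 12 (3R)-3-hydroxy-3-methyldihydrofuran-2(3H)-one
Product: 13 methyl (2R)-4-bromo-2-hydroxy-2-methylbutanoate
Conditions: dry HBr, MeOH, 0 °C to rt
Reagents that add atoms: hydrogen bromide, Br; methanol, CO
Why: Lactone ring-opening by SN2 attack of bromide at the O–CH2 carbon followed by Fischer esterification of the liberated acid should give the bromo ester, the tertiary α-hydroxy ester centre being inert to ionisation.

**Annulation and endgame (steps 9–13)**

Step 9
Reactants: 8 1-iodo-5-(methoxymethoxy)-3-methyl-2-(3-methylbut-2-en-1-yl)benzene; 13 methyl (2R)-4-bromo-2-hydroxy-2-methylbutanoate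
Product: 14 methyl (2R)-5-(methoxymethoxy)-2,7-dimethyl-8-(3-methylbut-2-en-1-yl)-3,4-dihydro-2H-chromene-2-carboxylate
Conditions: Pd(OAc)2 (10 mol%), XPhos (20 mol%), norbornene (2 equiv), K2CO3 (3 equiv), MeCN, 85 °C
Reagents that add atoms: none
Why: Proposed new method: zerovalent palladium inserts into the C–I bond of 8, norbornene insertion and carbonate-assisted palladation of the only free ortho C–H (between iodine and OMOM) give the aryl–norbornyl palladacycle, which takes up the primary bromide 13 by oxidative addition to tetravalent palladium and forms the aryl–CH2 bond (C4–C4a) by reductive elimination; norbornene is then expelled by β-carbon elimination because both ortho positions are now substituted, and the aryl–palladium bromide at the former C–I carbon binds the deprotonated tertiary hydroxyl and forms the O1–C8a bond by C–O reductive elimination. The closest known reaction types are the Catellani ortho-alkylation with primary alkyl bromides, the palladium/norbornene annulation of aryl iodides with epoxides to 2,3-dihydrobenzofurans and the Buchwald intramolecular etherification of tertiary alcohols to chromans; what is new is their merger into a six-membered annulation with a γ-bromo tertiary alcohol. The dihydropyran ring is closed by C(aryl)–O reductive elimination from a seven-membered oxapalladacycle, formally a 6-exo O-arylation. No new stereocentre is formed: C2 is the quaternary carbinol carbon of 13, no bond to it is made or broken and it bears no enolisable hydrogen, so the (R) configuration from (R)-citramalic acid is carried through. The step needs mono-alkylation at one ortho position and ring closure in preference to protodepalladation or cyclisation of 13 to an oxetane: the prenyl group blocks the second ortho position and forces norbornene extrusion, the tertiary alkoxide has no β-hydrogen, the bulky biaryl phosphine XPhos favours C–O reductive elimination, and K2CO3 is too weak to cyclise free 13.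

Step 10
Reactants: 14 methyl (2R)-5-(methoxymethoxy)-2,7-dimethyl-8-(3-methylbut-2-en-1-yl)-3,4-dihydro-2H-chromene-2-carboxylate
Product: 15 methyl (2R)-5-hydroxy-2,7-dimethyl-8-(3-methylbut-2-en-1-yl)-3,4-dihydro-2H-chromene-2-carboxylate
Conditions: HCl (3 M in MeOH), 40 °C
Reagents that add atoms: none
Why: Acid-catalysed acetal cleavage (MOM removal) frees the phenol before the acid-sensitive dienyl ether exists; the prenyl group has no ortho hydroxyl to cyclise onto and the methyl ester is unchanged in methanol.

Step 11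
Reactants: 15 methyl (2R)-5-hydroxy-2,7-dimethyl-8-(3-methylbut-2-en-1-yl)-3,4-dihydro-2H-chromene-2-carboxylate
Product: 16 (2R)-5-hydroxy-2,7-dimethyl-8-(3-methylbut-2-en-1-yl)-3,4-dihydro-2H-chromene-2-carbaldehyde
Conditions: i-Bu2AlH (3.3 equiv), CH2Cl2, −78 °C; Rochelle salt work-up
Reagents that add atoms: none
Why: Partial ester reduction with i-Bu2AlH should stop at the chelated aluminium hemiacetal of the α-aryloxy ester at −78 °C and release the aldehyde on work-up, and the quaternary C2 cannot epimerise.

Step 12
Reactants: 16 (2R)-5-hydroxy-2,7-dimethyl-8-(3-methylbut-2-en-1-yl)-3,4-dihydro-2H-chromene-2-carbaldehyde; 17 diethyl (3-methylbut-2-en-1-yl)phosphonate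
Product: 18 (2R)-2,7-dimethyl-8-(3-methylbut-2-en-1-yl)-2-[(1E)-4-methylpenta-1,3-dien-1-yl]-3,4-dihydro-2H-chromen-5-ol
Conditions: 17 (2.5 equiv), n-BuLi (2.5 equiv), THF, −78 °C to rt
Reagents that add atoms: none
Why: Horner–Wadsworth–Emmons olefination with the lithiated allylic phosphonate (the excess covers the phenol proton) reacts at the phosphorus-bearing carbon and should give the (E)-alkene under thermodynamic control, since the (Z)-isomer suffers allylic strain against the quaternary C2.

Step 13
Reactants: 18 (2R)-2,7-dimethyl-8-(3-methylbut-2-en-1-yl)-2-[(1E)-4-methylpenta-1,3-dien-1-yl]-3,4-dihydro-2H-chromen-5-ol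
Product: 19 (2R)-5-hydroxy-2,7-dimethyl-8-(3-methylbut-2-en-1-yl)-2-[(1E)-4-methylpenta-1,3-dien-1-yl]-3,4-dihydro-2H-chromene-6-carboxylic acid
Conditions: MeOMgOCO2Me (2 M in DMF, excess), 120 °C; then 1 M HCl, 0 °C
Reagents that add atoms: methyl magnesium carbonate, CO[Mg]OC(=O)OC
Why: Stiles ortho-carboxylation with methyl magnesium carbonate (Kolbe–Schmitt type, known for cannabinoid acids) should deliver CO2 to C6, the only free ring position and ortho to the phenol, as a magnesium salicylate chelate that cold acid releases.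

**Compound list**

1 | 2-iodo-6-methylbenzoic acid | Cc1cccc(I)c1C(=O)O | starting material
2 | (2-iodo-6-methylphenyl)methanol | Cc1cccc(I)c1CO | intermediate
3 | 2-(bromomethyl)-1-iodo-3-methylbenzene | Cc1cccc(I)c1CBr | intermediate
4 | (2-methylprop-1-en-1-yl)magnesium bromide | CC(C)=C[Mg]Br | starting material
5 | 1-iodo-3-methyl-2-(3-methylbut-2-en-1-yl)benzene | Cc1cccc(I)c1CC=C(C)C | intermediate
6 | 2-[3-iodo-5-methyl-4-(3-methylbut-2-en-1-yl)phenyl]-4,4,5,5-tetramethyl-1,3,2-dioxaborolane | Cc1cc(B2OC(C)(C)C(C)(C)O2)cc(I)c1CC=C(C)C | intermediate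
7 | 3-iodo-5-methyl-4-(3-methylbut-2-en-1-yl)phenol | Cc1cc(O)cc(I)c1CC=C(C)C | intermediate
8 | 1-iodo-5-(methoxymethoxy)-3-methyl-2-(3-methylbut-2-en-1-yl)benzene | Cc1cc(OCOC)cc(I)c1CC=C(C)C | intermediate
9 | (R)-citramalic acid, (2R)-2-hydroxy-2-methylbutanedioic acid | OC(=O)[C@@](O)(C)CC(=O)O | starting material
10 | 2-[(4R)-2,2,4-trimethyl-5-oxo-1,3-dioxolan-4-yl]acetic acid | O=C1OC(C)(C)O[C@]1(C)CC(=O)O | intermediate
11 | (5R)-5-(2-hydroxyethyl)-2,2,5-trimethyl-1,3-dioxolan-4-one | O=C1OC(C)(C)O[C@]1(C)CCO | intermediate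
12 | (3R)-3-hydroxy-3-methyldihydrofuran-2(3H)-one | O=C1OCC[C@@]1(C)O | intermediate
13 | methyl (2R)-4-bromo-2-hydroxy-2-methylbutanoate | COC(=O)[C@@](O)(C)CCBr | intermediate
14 | methyl (2R)-5-(methoxymethoxy)-2,7-dimethyl-8-(3-methylbut-2-en-1-yl)-3,4-dihydro-2H-chromene-2-carboxylate | COC(=O)[C@@]1(C)CCc2c(OCOC)cc(C)c(CC=C(C)C)c2O1 | intermediate
15 | methyl (2R)-5-hydroxy-2,7-dimethyl-8-(3-methylbut-2-en-1-yl)-3,4-dihydro-2H-chromene-2-carboxylate | COC(=O)[C@@]1(C)CCc2c(O)cc(C)c(CC=C(C)C)c2O1 | intermediate
16 | (2R)-5-hydroxy-2,7-dimethyl-8-(3-methylbut-2-en-1-yl)-3,4-dihydro-2H-chromene-2-carbaldehyde | O=C[C@@]1(C)CCc2c(O)cc(C)c(CC=C(C)C)c2O1 | intermediate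
17 | diethyl (3-methylbut-2-en-1-yl)phosphonate | CCOP(=O)(CC=C(C)C)OCC | starting material
18 | (2R)-2,7-dimethyl-8-(3-methylbut-2-en-1-yl)-2-[(1E)-4-methylpenta-1,3-dien-1-yl]-3,4-dihydro-2H-chromen-5-ol | CC(C)=C/C=C/[C@@]1(C)CCc2c(O)cc(C)c(CC=C(C)C)c2O1 | intermediate
19 | (2R)-5-hydroxy-2,7-dimethyl-8-(3-methylbut-2-en-1-yl)-2-[(1E)-4-methylpenta-1,3-dien-1-yl]-3,4-dihydro-2H-chromene-6-carboxylic acid | CC(C)=C/C=C/[C@@]1(C)CCc2c(O)c(C(=O)O)c(C)c(CC=C(C)C)c2O1 | target

Total step count: 13
Longest linear sequence: 10 steps (steps 1–5, then 9–13)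

**Steps most likely to fail**

1. Step 9. After the ortho-alkylation the C–O reductive elimination may be slower than protodepalladation of the aryl–palladium intermediate, or 13 may be consumed by base-induced cyclisation before it reaches the palladacycle. The fallback makes the two bonds in separate, known operations; it sets out from 8 and 13 and returns at 14.
   - Iodine–magnesium exchange on 8 (i-PrMgCl·LiCl, THF, −20 °C) and quench with BrCl2C–CCl2Br should give the aryl bromide 1-bromo-5-(methoxymethoxy)-3-methyl-2-(3-methylbut-2-en-1-yl)benzene F1.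
   - Directed ortho-lithiation of the C–H flanked by bromine and OMOM (LDA, THF, −78 °C) and quench with I2 should give 1-bromo-2-iodo-3-(methoxymethoxy)-5-methyl-6-(3-methylbut-2-en-1-yl)benzene F2.
   - In parallel, 13 is silylated (Et3SiOTf, 2,6-lutidine, CH2Cl2) to methyl (2R)-4-bromo-2-methyl-2-[(triethylsilyl)oxy]butanoate F3.
   - F3 is converted into its alkylzinc bromide (Zn, LiCl, THF, 50 °C) and joined to the C–I bond of F2 by Negishi coupling (Pd(OAc)2, SPhos, THF, rt) to give methyl (2R)-4-[2-bromo-6-(methoxymethoxy)-4-methyl-3-(3-methylbut-2-en-1-yl)phenyl]-2-methyl-2-[(triethylsilyl)oxy]butanoate F4.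
   - Et3N·3HF in THF frees the tertiary alcohol methyl (2R)-4-[2-bromo-6-(methoxymethoxy)-4-methyl-3-(3-methylbut-2-en-1-yl)phenyl]-2-hydroxy-2-methylbutanoate F5.
   - Buchwald intramolecular etherification (Pd(OAc)2, 2-(di-tert-butylphosphino)-1,1'-binaphthyl, Cs2CO3, toluene, 80 °C) closes the O1–C8a bond and gives 14.

2. Step 13. The thermal carboxylation is reversible, so decarboxylation during work-up or slow thermal degradation of the dienyl aryl ether at 120 °C may erode the product. The fallback sets out from 18 and returns at 19.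
   - Casnati–Skattebøl ortho-formylation (MgCl2, Et3N, paraformaldehyde, MeCN, 75 °C) at the only free position should give (2R)-5-hydroxy-2,7-dimethyl-8-(3-methylbut-2-en-1-yl)-2-[(1E)-4-methylpenta-1,3-dien-1-yl]-3,4-dihydro-2H-chromene-6-carbaldehyde F7.
   - Pinnick oxidation (NaClO2, NaH2PO4, large excess of 2-methylbut-2-ene, t-BuOH/H2O, 0 °C) then gives 19.

3. Step 12. Addition of the allylic phosphonate anion to the hindered aldehyde may be slow, may occur partly through the γ-carbon, or may give incomplete (E)-selectivity. The fallback sets out from 16 and returns at 18.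
   - Seyferth–Gilbert homologation with the Ohira–Bestmann reagent (dimethyl (1-diazo-2-oxopropyl)phosphonate, K2CO3, MeOH, rt) should give the alkyne (2R)-2-ethynyl-2,7-dimethyl-8-(3-methylbut-2-en-1-yl)-3,4-dihydro-2H-chromen-5-ol F6.
   - Syn-hydrozirconation of the terminal alkyne (Cp2Zr(H)Cl, 2.2 equiv, THF, rt) followed by Negishi-type coupling with 1-bromo-2-methylprop-1-ene (ZnCl2, Pd(PPh3)4 5 mol%, rt) fixes the (E)-geometry and gives 18.

Further compounds
F1 | step 9 | 1-bromo-5-(methoxymethoxy)-3-methyl-2-(3-methylbut-2-en-1-yl)benzene | Cc1cc(OCOC)cc(Br)c1CC=C(C)C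
F2 | step 9 | 1-bromo-2-iodo-3-(methoxymethoxy)-5-methyl-6-(3-methylbut-2-en-1-yl)benzene | Cc1cc(OCOC)c(I)c(Br)c1CC=C(C)C
F3 | step 9 | methyl (2R)-4-bromo-2-methyl-2-[(triethylsilyl)oxy]butanoate | COC(=O)[C@@](O[Si](CC)(CC)CC)(C)CCBr
F4 | step 9 | methyl (2R)-4-[2-bromo-6-(methoxymethoxy)-4-methyl-3-(3-methylbut-2-en-1-yl)phenyl]-2-methyl-2-[(triethylsilyl)oxy]butanoate | COC(=O)[C@@](O[Si](CC)(CC)CC)(C)CCc1c(OCOC)cc(C)c(CC=C(C)C)c1Br
F5 | step 9 | methyl (2R)-4-[2-bromo-6-(methoxymethoxy)-4-methyl-3-(3-methylbut-2-en-1-yl)phenyl]-2-hydroxy-2-methylbutanoate | COC(=O)[C@@](O)(C)CCc1c(OCOC)cc(C)c(CC=C(C)C)c1Br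
F6 | step 12 | (2R)-2-ethynyl-2,7-dimethyl-8-(3-methylbut-2-en-1-yl)-3,4-dihydro-2H-chromen-5-ol | C#C[C@@]1(C)CCc2c(O)cc(C)c(CC=C(C)C)c2O1
F7 | step 13 | (2R)-5-hydroxy-2,7-dimethyl-8-(3-methylbut-2-en-1-yl)-2-[(1E)-4-methylpenta-1,3-dien-1-yl]-3,4-dihydro-2H-chromene-6-carbaldehyde | CC(C)=C/C=C/[C@@]1(C)CCc2c(O)c(C=O)c(C)c(CC=C(C)C)c2O1
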